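Target at 4.0 d is the wanted product of this flask, and two earlier runs with less solid reagent already bear on it.

| setting | dusk | winter | flask |
|---|---|---|---|
| substrate | 0.22 M | 0.22 M | 0.22 M |
| solid reagent | 0.55 equiv | 0.83 equiv | 1.10 equiv |
| remark | run made earlier | run made earlier |  |
| time |  |  | 4.0 d |

| run | time / d | target / % | substrate / % |
|---|---|---|---|
| dusk | 0.625 | 1.1 | 97.5 |
| dusk | 1.25 | 3.0 | 95.0 |
| dusk | 2.08 | 5.2 | 94.3 |
| dusk | 2.50 | 5.5 | 91.9 |
| dusk | 3.00 | 6.6 | 90.0 |
| dusk | 4.00 | 11.5 | 87.3 |
| winter | 0.333 | 0 | 99.0 |
| winter | 0.500 | 0 | 97.1 |
| winter | 0.833 | 1.2 | 95.8 |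
| winter | 1.67 | 3.8 | 94.3 |
| winter | 2.50 | 6.1 | 92.0 |
| winter | 4.00 | 10.7 | 87.8 |

(readings scatter by 1 percentage point)

- solid reagent is a solid; its amount is given per volume of the solution
- at the start none of the solid reagent is in solution

- Thursday's: doubling the solubility of the solid reagent, all else as stated
- Tuesday's: doubling the dissolution coefficient of the solid reagent, all else as stated

- target at 4.0 d, in percent of the substrate charged
- the change that raises the amount of target at 4.0 d, in percent of the substrate charged most ("none" if none brings more than 2 percentage points) (Thursday's / Tuesday's / none)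
- amount of target at 4.0 d, in percent of the substrate charged, after Tuesday's

One way for more solid reagent to bring more target is for the solid, as limiting reagent, to run out within the run. The substrate lost by 4.0 d averages 12.5 % in the two runs. If this flask loses the same share, my reckoning gives it L = 88.7 %, where L is the share of the solid charge left once one solid reagent is counted per substrate lost, that is, one minus loss over equivalents. The earlier runs give:

dusk run: L = 76.9 %

winter run: L = 85.3 %

Neither value of L comes near zero, and the last target readings of the two runs lie 0.8 percentage points apart, with a scatter of 1 point per reading. This flask's reckoned L stands further from zero than that of either run, so my reckoning takes the mean of the two readings, 11.1 %.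

The forecast gives 11 %, names Thursday's, and puts Tuesday's at 11.5 %, “since dissolution isn't limiting”.

The flask gives 10.8 %, and Thursday's stays best, but Tuesday's reaches 19.6 %; partner stood at 8.17 % of saturation at 0.400 d.

    substrate + partner → intermediate A (k = 0.790 /M/h)
    intermediate B ⇌ intermediate C (K = 0.610, k = 0.0200 /h)
    substrate + partner → target (k = 0.210 /M/h)
    partner → decomposed reagent (k = 0.0160 /h)
    solid reagent ⇌ partner, rate k5*(cs5 - [partner]) while solid is left; crystals form when [partner] > cs5 (solubility = 17.0 mM, k = 0.0230 /h)
    intermediate A → target (k = 0.0400 /h)
    partner + intermediate A ⇌ intermediate B (K = 3.30 /M, k = 0.00470 /M/h)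
    intermediate C → side product (k = 0.0230 /h)

Against L of 88.7 %, this flask holds 85.9 % of its solid reagent at 4.00 d. For the neighbour flask with 0.280 equiv, the same loss gives L = 55.4 %, still above zero; that flask keeps 47 % of its charge, solid or dissolved, and gives 10.8 % target.

The runs were computed on assumed constants; noise was put on by code.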